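**Plan**
1. The retrosynthesis cuts C11=C12 and C11'=C12' (two Wittig disconnections) into a furanoid C15 phosphonium salt, the C10 trienedial and an ε-ring C15 phosphonium salt. Inside the furanoid piece it then cuts O–C5 (C6=C7 being traced back to a C6 selenide), C8–C9 and C6–C7.
2. Enabling feature: the quaternary C5 (methyl and ring oxygen) next to the C6=C7 alkene of the fused dihydrofuran corresponds to a C5=C6 cyclohexene alkene attacked by a C8 hydroxyl. C1 and C5 carry no hydrogen, so elimination from C6 can only give back C6=C7.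
3. Forward, furanoid half: actinol → enol triflate → allylation and oxidative cleavage to the C8 aldehyde → alkenylchromium addition, oxidation and oxazaborolidine reduction (sets C8) → selenoetherification closes the five-membered oxygen ring on the existing cyclohexene → selenoxide elimination → phosphonium salt.
4. Forward, ε half and union: (R)-α-ionone → C15 dienoate → ring enone → trans alcohol → phosphonium salt; Wittig with the C10 dialdehyde, Wittig with the furanoid salt, desilylation.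
5. Stereochemistry: C3 comes from actinol, C8 from catalyst-controlled ketone reduction, C5 (and transient C6) from anti addition across C5=C6 steered by the C3 silyloxy group, C6' from (R)-α-ionone, and C3' from face-selective hydride delivery. The all-E chain comes from E-retentive couplings and Z→E equilibration.

Key step: step 10

Remark: positions are given in carotenoid numbering; the target is read as the all-E (3S,5R,8S,3'R,6'R)-5,8-epoxy-5,8-dihydro-β,ε-carotene-3,3'-diol, and (R)-α-ionone, actinol and the C10 trienedial are taken as purchasable in the stated form. TBS = tert-butyldimethylsilyl.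

Step 1
Reactants: 1 (4R,6R)-4-hydroxy-2,2,6-trimethylcyclohexan-1-one (actinol)
Product: 2 (4R,6R)-4-(TBSO)-2,2,6-trimethylcyclohexan-1-one
Conditions: TBSCl, imidazole, DMF, rt
Reagents that add atoms: tert-butyldimethylsilyl chloride, CC(C)(C)[Si](C)(C)Cl
Why: Routine silylation of the secondary alcohol (imidazole-promoted) should leave the hindered ketone and both stereocentres untouched.

Step 2
Reactants: 2 (4R,6R)-4-(TBSO)-2,2,6-trimethylcyclohexan-1-one
Product: 3 (4R)-4-(TBSO)-2,6,6-trimethylcyclohex-1-en-1-yl trifluoromethanesulfonate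
Conditions: LiN(i-Pr)2, THF, −78 → 0 °C; PhNTf2, 0 °C → rt
Reagents that add atoms: N-phenylbis(trifluoromethanesulfonimide), O=S(=O)(N(c1ccccc1)S(=O)(=O)C(F)(F)F)C(F)(F)F
Why: Only one α-carbon carries hydrogen (the other is quaternary), so deprotonation should give a single tetrasubstituted enolate that is O-sulfonylated (enol triflate formation); the methyl-bearing stereocentre vanishes and the silyloxy centre is kept.

Step 3
Reactants: 3 (4R)-4-(TBSO)-2,6,6-trimethylcyclohex-1-en-1-yl trifluoromethanesulfonate; 4 allyltributylstannane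
Product: 5 tert-butyldimethyl{[(1R)-3,5,5-trimethyl-4-(prop-2-en-1-yl)cyclohex-3-en-1-yl]oxy}silane
Conditions: Pd(PPh3)4 (5 mol%), LiCl, THF, 65 °C
Reagents that add atoms: none
Why: Stille coupling (oxidative addition of zerovalent palladium into the vinyl triflate, chloride-assisted transmetalation from tin, reductive elimination) should forge C6–C7 on this hindered triflate class without touching the silyl ether.

Step 4
Reactants: 5 tert-butyldimethyl{[(1R)-3,5,5-trimethyl-4-(prop-2-en-1-yl)cyclohex-3-en-1-yl]oxy}silane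
Product: 7 2-[(4R)-4-(TBSO)-2,6,6-trimethylcyclohex-1-en-1-yl]acetaldehyde, via vicinal diol 6 (not isolated)
Conditions: OsO4 (2 mol%), NaIO4, 2,6-lutidine, dioxane/H2O, rt
Reagents that add atoms: osmium tetroxide, O=[Os](=O)(=O)=O; sodium periodate, [Na+].[O-]I(=O)(=O)=O
Why: Lemieux–Johnson cleavage should work because OsO4 dihydroxylates the open monosubstituted alkene much faster than the shielded tetrasubstituted ring alkene, and the lutidine buffer keeps the β,γ-unsaturated aldehyde from moving into conjugation.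

Step 5
Reactants: 8 but-2-yn-1-ol
Product: 9 (E)-3-iodobut-2-en-1-ol
Conditions: Cp2ZrHCl (2.2 equiv), THF, rt; I2, 0 °C
Reagents that add atoms: iodine, I-I
Why: Schwartz hydrozirconation adds Zr–H syn with zirconium settling (excess reagent equilibrates) on the methyl-bearing carbon remote from oxygen, and iodinolysis with retention should give the iodide with iodine trans to CH2OH.

Step 6
Reactants: 9 (E)-3-iodobut-2-en-1-ol
Product: 10 (E)-3-iodobut-2-en-1-yl 2,2-dimethylpropanoate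
Conditions: t-BuCOCl, pyridine, DMAP (cat.), CH2Cl2, 0 °C → rt
Reagents that add atoms: pivaloyl chloride, CC(C)(C)C(=O)Cl
Why: Standard acylation gives an ester that tolerates the organochromium chemistry, the oxidation and the borane reduction that follow.

Step 7
Reactants: 7 2-[(4R)-4-(TBSO)-2,6,6-trimethylcyclohex-1-en-1-yl]acetaldehyde; 10 (E)-3-iodobut-2-en-1-yl 2,2-dimethylpropanoate
Product: 11 (2E)-4-hydroxy-5-[(4R)-4-(TBSO)-2,6,6-trimethylcyclohex-1-en-1-yl]-3-methylpent-2-en-1-yl 2,2-dimethylpropanoate (both C4 epimers)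
Conditions: CrCl2 (4 equiv), NiCl2 (2 mol%), DMF, rt
Reagents that add atoms: none
Why: Nozaki–Hiyama–Kishi coupling (zerovalent nickel inserts into C–I, transmetalation gives an alkenyl species of trivalent chromium) should add only to the aldehyde with retention of alkene geometry and form C8–C9; both C8 epimers are accepted because step 8 erases the centre.

Step 8
Reactants: 11 (2E)-4-hydroxy-5-[(4R)-4-(TBSO)-2,6,6-trimethylcyclohex-1-en-1-yl]-3-methylpent-2-en-1-yl 2,2-dimethylpropanoate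
Product: 12 (2E)-5-[(4R)-4-(TBSO)-2,6,6-trimethylcyclohex-1-en-1-yl]-3-methyl-4-oxopent-2-en-1-yl 2,2-dimethylpropanoate
Conditions: Dess–Martin periodinane, pyridine, CH2Cl2, 0 °C
Reagents that add atoms: none
Why: Dess–Martin oxidation under pyridine buffering should give the enone without acid or base strong enough to pull the ring alkene into conjugation.

Step 9
Reactants: 12 (2E)-5-[(4R)-4-(TBSO)-2,6,6-trimethylcyclohex-1-en-1-yl]-3-methyl-4-oxopent-2-en-1-yl 2,2-dimethylpropanoate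
Product: 13 (2E,4S)-4-hydroxy-5-[(4R)-4-(TBSO)-2,6,6-trimethylcyclohex-1-en-1-yl]-3-methylpent-2-en-1-yl 2,2-dimethylpropanoate
Conditions: (R)-2-methyl-CBS-oxazaborolidine (20 mol%), catecholborane, toluene, −78 °C
Reagents that add atoms: none
Why: Corey–Bakshi–Shibata reduction sets C8: the (R)-oxazaborolidine binds the ketone with the α-methylalkenyl group as the large substituent and delivers hydride to one face, giving the (S)-carbinol by analogy with (S)-1-phenylethanol from acetophenone, while low temperature and catecholborane avoid hydroboration and 1,4-reduction.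

Step 10
Reactants: 13 (2E,4S)-4-hydroxy-5-[(4R)-4-(TBSO)-2,6,6-trimethylcyclohex-1-en-1-yl]-3-methylpent-2-en-1-yl 2,2-dimethylpropanoate
Product: 14 (2E)-3-[(2S,3aR,6S,7aR)-6-(TBSO)-4,4,7a-trimethyl-3a-(phenylselanyl)octahydro-1-benzofuran-2-yl]but-2-en-1-yl 2,2-dimethylpropanoate
Conditions: N-(phenylseleno)phthalimide (1.3 equiv), camphorsulfonic acid (5 mol%), CH2Cl2, −20 → 0 °C
Reagents that add atoms: N-(phenylseleno)phthalimide, O=C1N([Se]c2ccccc2)C(=O)c2ccccc12
Why: The acid-activated selenium reagent transfers PhSe+ reversibly to the electron-rich tetrasubstituted C5=C6 bond, and the C8 hydroxyl opens the seleniranium ion at C5 from the opposite face, forming O–C5 and C6–Se; the closest known reaction is the phenylselenoetherification of homoallylic alcohols to 3-selanyl tetrahydrofurans. The five-membered oxygen ring closes in the 5-endo mode (C5 and C6 both lie inside the new ring), the 4-exo path at C6 leading to a strained oxetane, so the tether length alone fixes regiochemistry on an alkene whose two carbons are equally substituted. C5 is controlled by the C3 silyloxy group: trans-diaxial opening puts the new C5–O bond axial, which is only comfortable on the face anti to the equatorial C3–OTBS (the other face would force O, OTBS and the axial C1 methyl syn-axial), and reversibility of ion formation funnels material through this pathway. C6 follows from the anti addition (Se trans to the new C–O, hence a cis-fused bicycle), and C8, set in step 9, is not touched. The step needs chemoselectivity for the ring alkene over C9=C10, which is deactivated by two allylic C–O bonds and has no hydroxyl placed to trap its seleniranium ion, so addition there should revert.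

Step 11
Reactants: 14 (2E)-3-[(2S,3aR,6S,7aR)-6-(TBSO)-4,4,7a-trimethyl-3a-(phenylselanyl)octahydro-1-benzofuran-2-yl]but-2-en-1-yl 2,2-dimethylpropanoate
Product: 16 (2E)-3-[(2S,6S,7aR)-6-(TBSO)-4,4,7a-trimethyl-2,4,5,6,7,7a-hexahydro-1-benzofuran-2-yl]but-2-en-1-yl 2,2-dimethylpropanoate, via selenoxide 15 (not isolated)
Conditions: mCPBA (1.05 equiv), CH2Cl2, −78 °C; i-Pr2NH, −78 °C → rt
Reagents that add atoms: none
Why: Oxidation at selenium followed by selenoxide syn-elimination should give C6=C7 only, because C7 holds the sole β-hydrogen (C1 and C5 are quaternary) and one of its hydrogens is cis to selenium, while the amine traps the selenenic acid.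

Step 12
Reactants: 16 (2E)-3-[(2S,6S,7aR)-6-(TBSO)-4,4,7a-trimethyl-2,4,5,6,7,7a-hexahydro-1-benzofuran-2-yl]but-2-en-1-yl 2,2-dimethylpropanoate
Product: 17 (2E)-3-[(2S,6S,7aR)-6-(TBSO)-4,4,7a-trimethyl-2,4,5,6,7,7a-hexahydro-1-benzofuran-2-yl]but-2-en-1-ol
Conditions: i-Bu2AlH (2.2 equiv), CH2Cl2, −78 °C; Rochelle salt work-up
Reagents that add atoms: none
Why: Reductive cleavage of the pivalate is the only reaction open to the hydride, and the non-acidic conditions spare the doubly allylic C8–O bond.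

Step 13
Reactants: 17 (2E)-3-[(2S,6S,7aR)-6-(TBSO)-4,4,7a-trimethyl-2,4,5,6,7,7a-hexahydro-1-benzofuran-2-yl]but-2-en-1-ol
Product: 19 {(2E)-3-[(2S,6S,7aR)-6-(TBSO)-4,4,7a-trimethyl-2,4,5,6,7,7a-hexahydro-1-benzofuran-2-yl]but-2-en-1-yl}triphenylphosphonium bromide, via allylic bromide 18 (not isolated)
Conditions: CBr4, PPh3 (1.2 equiv each), 2,6-lutidine, CH2Cl2, −20 °C; then PPh3 (1.5 equiv), rt
Reagents that add atoms: carbon tetrabromide, BrC(Br)(Br)Br; triphenylphosphine, c1ccc(cc1)P(c1ccccc1)c1ccccc1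
Why: Appel bromination under buffered conditions and SN2 quaternisation of the primary allylic bromide should give the Wittig salt without the acid that could epimerise C8.

Step 14
Reactants: 20 (R)-α-ionone; 21 triethyl phosphonoacetate
Product: 22 ethyl (2E,4E)-3-methyl-5-[(1R)-2,6,6-trimethylcyclohex-2-en-1-yl]penta-2,4-dienoate
Conditions: NaH, THF, 0 → 40 °C; 2Z isomer removed by chromatography
Reagents that add atoms: none
Why: Horner–Wadsworth–Emmons olefination of the methyl ketone should give mainly the 2E dienoate, and the phosphonate anion is too weak a base to enolise the shielded C6'–H, so the stereocentre is kept.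

Step 15
Reactants: 22 ethyl (2E,4E)-3-methyl-5-[(1R)-2,6,6-trimethylcyclohex-2-en-1-yl]penta-2,4-dienoate
Product: 23 ethyl (2E,4E)-3-methyl-5-[(1R)-2,6,6-trimethyl-4-oxocyclohex-2-en-1-yl]penta-2,4-dienoate
Conditions: t-BuOOH (70% aq.), Rh2(cap)4 (1 mol%), K2CO3 (cat.), CH2Cl2, rt
Reagents that add atoms: tert-butyl hydroperoxide, CC(C)(C)OO
Why: Radical allylic oxidation (tert-butylperoxy chain under dirhodium caprolactamate catalysis) should attack the accessible ring CH2 next to the trisubstituted alkene and collapse to the enone, the shielded tertiary C6'–H and the electron-poor dienoate positions reacting more slowly.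

Step 16
Reactants: 23 ethyl (2E,4E)-3-methyl-5-[(1R)-2,6,6-trimethyl-4-oxocyclohex-2-en-1-yl]penta-2,4-dienoate
Product: 24 ethyl (2E,4E)-5-[(1R,4R)-4-hydroxy-2,6,6-trimethylcyclohex-2-en-1-yl]-3-methylpenta-2,4-dienoate
Conditions: LiBH(s-Bu)3 (1.1 equiv), THF, −78 °C
Reagents that add atoms: none
Why: 1,2-Reduction of the β,β-disubstituted cyclohexenone sets C3': in the half-chair that carries the side chain pseudo-axially, the axial C1' methyl blocks the opposite face, so the bulky hydride should enter from the side-chain face and place the hydroxyl trans to the chain (4R), leaving the ester alone at −78 °C.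

Step 17
Reactants: 24 ethyl (2E,4E)-5-[(1R,4R)-4-hydroxy-2,6,6-trimethylcyclohex-2-en-1-yl]-3-methylpenta-2,4-dienoate
Product: 25 ethyl (2E,4E)-5-[(1R,4R)-4-(TBSO)-2,6,6-trimethylcyclohex-2-en-1-yl]-3-methylpenta-2,4-dienoate
Conditions: TBSCl, imidazole, DMF, rt
Reagents that add atoms: tert-butyldimethylsilyl chloride, CC(C)(C)[Si](C)(C)Cl
Why: Silylation masks the ring allylic alcohol so that only the primary alcohol made in step 18 is brominated in step 19.

Step 18
Reactants: 25 ethyl (2E,4E)-5-[(1R,4R)-4-(TBSO)-2,6,6-trimethylcyclohex-2-en-1-yl]-3-methylpenta-2,4-dienoate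
Product: 26 (2E,4E)-5-[(1R,4R)-4-(TBSO)-2,6,6-trimethylcyclohex-2-en-1-yl]-3-methylpenta-2,4-dien-1-ol
Conditions: i-Bu2AlH (2.2 equiv), CH2Cl2, −78 °C
Reagents that add atoms: none
Why: 1,2-Reduction of the dienoate to the allylic alcohol is standard and keeps both alkene geometries.

Step 19
Reactants: 26 (2E,4E)-5-[(1R,4R)-4-(TBSO)-2,6,6-trimethylcyclohex-2-en-1-yl]-3-methylpenta-2,4-dien-1-ol
Product: 28 {(2E,4E)-5-[(1R,4R)-4-(TBSO)-2,6,6-trimethylcyclohex-2-en-1-yl]-3-methylpenta-2,4-dien-1-yl}triphenylphosphonium bromide, via dienyl bromide 27 (not isolated)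
Conditions: CBr4, PPh3 (1.2 equiv each), 2,6-lutidine, CH2Cl2, −20 °C; then PPh3 (1.5 equiv), rt
Reagents that add atoms: carbon tetrabromide, BrC(Br)(Br)Br; triphenylphosphine, c1ccc(cc1)P(c1ccccc1)c1ccccc1
Why: Appel bromination and quaternisation avoid the acidic salt-forming conditions that would ionise the ring allylic C3'–O bond.

Step 20
Reactants: 28 {(2E,4E)-5-[(1R,4R)-4-(TBSO)-2,6,6-trimethylcyclohex-2-en-1-yl]-3-methylpenta-2,4-dien-1-yl}triphenylphosphonium bromide; 29 (2E,4E,6E)-2,7-dimethylocta-2,4,6-trienedial (3 equiv)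
Product: 30 (2E,4E,6E,8E,10E,12E)-13-[(1R,4R)-4-(TBSO)-2,6,6-trimethylcyclohex-2-en-1-yl]-2,7,11-trimethyltrideca-2,4,6,8,10,12-hexaenal
Conditions: NaOMe, CH2Cl2/MeOH, 0 °C → rt (salt and base added slowly to 29); then I2 (cat.), CH2Cl2, rt, light
Reagents that add atoms: none
Why: Wittig olefination of the allylic ylide with one formyl group of the symmetrical dialdehyde forms C11'=C12'; excess dialdehyde and inverse addition should suppress double condensation, and iodine equilibration converts the Z isomer at the new bond to all-E.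

Step 21
Reactants: 19 {(2E)-3-[(2S,6S,7aR)-6-(TBSO)-4,4,7a-trimethyl-2,4,5,6,7,7a-hexahydro-1-benzofuran-2-yl]but-2-en-1-yl}triphenylphosphonium bromide; 30 (2E,4E,6E,8E,10E,12E)-13-[(1R,4R)-4-(TBSO)-2,6,6-trimethylcyclohex-2-en-1-yl]-2,7,11-trimethyltrideca-2,4,6,8,10,12-hexaenal
Product: 31 all-E (3S,5R,8S,3'R,6'R)-3,3'-bis(TBSO)-5,8-epoxy-5,8-dihydro-β,ε-carotene
Conditions: NaOMe, CH2Cl2/MeOH, 0 °C → rt; then EtOAc, 70 °C, dark, argon
Reagents that add atoms: none
Why: Wittig olefination joins the halves at C11=C12; the ylide is a 4-alkoxy-3-methylbut-2-enylidene phosphorane of the kind long used as acetal-bearing C5 reagents in polyene synthesis and should not expel its allylic ring oxygen, and gentle heating isomerises the hindered 11Z isomer to all-E without acid.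

Step 22
Reactants: 31 all-E (3S,5R,8S,3'R,6'R)-3,3'-bis(TBSO)-5,8-epoxy-5,8-dihydro-β,ε-carotene
Product: 32 all-E (3S,5R,8S,3'R,6'R)-5,8-epoxy-5,8-dihydro-β,ε-carotene-3,3'-diol
Conditions: Bu4NF, THF, rt, dim light, argon
Reagents that add atoms: none
Why: Fluoride cleaves both silyl ethers under non-acidic conditions that spare the doubly allylic C8–O bond, the ε-ring allylic alcohol and the polyene.

**Compound list**
1 | (4R,6R)-4-hydroxy-2,2,6-trimethylcyclohexan-1-one (actinol) | C[C@@H]1C[C@@H](O)CC(C)(C)C1=O | starting material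
2 | (4R,6R)-4-(TBSO)-2,2,6-trimethylcyclohexan-1-one | C[C@@H]1C[C@@H](O[Si](C)(C)C(C)(C)C)CC(C)(C)C1=O | intermediate
3 | (4R)-4-(TBSO)-2,6,6-trimethylcyclohex-1-en-1-yl trifluoromethanesulfonate | CC1=C(OS(=O)(=O)C(F)(F)F)C(C)(C)C[C@H](O[Si](C)(C)C(C)(C)C)C1 | intermediate
4 | allyltributylstannane | C=CC[Sn](CCCC)(CCCC)CCCC | starting material
5 | tert-butyldimethyl{[(1R)-3,5,5-trimethyl-4-(prop-2-en-1-yl)cyclohex-3-en-1-yl]oxy}silane | CC1=C(CC=C)C(C)(C)C[C@H](O[Si](C)(C)C(C)(C)C)C1 | intermediate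
6 | 3-[(4R)-4-(TBSO)-2,6,6-trimethylcyclohex-1-en-1-yl]propane-1,2-diol (both C2 epimers) | CC1=C(CC(O)CO)C(C)(C)C[C@H](O[Si](C)(C)C(C)(C)C)C1 | intermediate (not isolated)
7 | 2-[(4R)-4-(TBSO)-2,6,6-trimethylcyclohex-1-en-1-yl]acetaldehyde | CC1=C(CC=O)C(C)(C)C[C@H](O[Si](C)(C)C(C)(C)C)C1 | intermediate
8 | but-2-yn-1-ol | CC#CCO | starting material
9 | (E)-3-iodobut-2-en-1-ol | C/C(I)=C\CO | intermediate
10 | (E)-3-iodobut-2-en-1-yl 2,2-dimethylpropanoate | C/C(I)=C\COC(=O)C(C)(C)C | intermediate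
11 | (2E)-4-hydroxy-5-[(4R)-4-(TBSO)-2,6,6-trimethylcyclohex-1-en-1-yl]-3-methylpent-2-en-1-yl 2,2-dimethylpropanoate (both C4 epimers) | CC1=C(CC(O)/C(C)=C/COC(=O)C(C)(C)C)C(C)(C)C[C@H](O[Si](C)(C)C(C)(C)C)C1 | intermediate
12 | (2E)-5-[(4R)-4-(TBSO)-2,6,6-trimethylcyclohex-1-en-1-yl]-3-methyl-4-oxopent-2-en-1-yl 2,2-dimethylpropanoate | CC1=C(CC(=O)/C(C)=C/COC(=O)C(C)(C)C)C(C)(C)C[C@H](O[Si](C)(C)C(C)(C)C)C1 | intermediate
13 | (2E,4S)-4-hydroxy-5-[(4R)-4-(TBSO)-2,6,6-trimethylcyclohex-1-en-1-yl]-3-methylpent-2-en-1-yl 2,2-dimethylpropanoate | CC1=C(C[C@H](O)/C(C)=C/COC(=O)C(C)(C)C)C(C)(C)C[C@H](O[Si](C)(C)C(C)(C)C)C1 | intermediate (key-step precursor)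
14 | (2E)-3-[(2S,3aR,6S,7aR)-6-(TBSO)-4,4,7a-trimethyl-3a-(phenylselanyl)octahydro-1-benzofuran-2-yl]but-2-en-1-yl 2,2-dimethylpropanoate | CC(C)(C)C(=O)OC/C=C(\C)[C@@H]1C[C@@]2([Se]c3ccccc3)C(C)(C)C[C@H](O[Si](C)(C)C(C)(C)C)C[C@@]2(C)O1 | intermediate (key-step product)
15 | selenoxide of 14 (either configuration at selenium) | CC(C)(C)C(=O)OC/C=C(\C)[C@@H]1C[C@@]2([Se](=O)c3ccccc3)C(C)(C)C[C@H](O[Si](C)(C)C(C)(C)C)C[C@@]2(C)O1 | intermediate (not isolated)
16 | (2E)-3-[(2S,6S,7aR)-6-(TBSO)-4,4,7a-trimethyl-2,4,5,6,7,7a-hexahydro-1-benzofuran-2-yl]but-2-en-1-yl 2,2-dimethylpropanoate | CC(C)(C)C(=O)OC/C=C(\C)[C@@H]1C=C2C(C)(C)C[C@H](O[Si](C)(C)C(C)(C)C)C[C@@]2(C)O1 | intermediate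
17 | (2E)-3-[(2S,6S,7aR)-6-(TBSO)-4,4,7a-trimethyl-2,4,5,6,7,7a-hexahydro-1-benzofuran-2-yl]but-2-en-1-ol | OC/C=C(\C)[C@@H]1C=C2C(C)(C)C[C@H](O[Si](C)(C)C(C)(C)C)C[C@@]2(C)O1 | intermediate
18 | (2S,6S,7aR)-2-[(2E)-4-bromobut-2-en-2-yl]-6-(TBSO)-4,4,7a-trimethyl-2,4,5,6,7,7a-hexahydro-1-benzofuran | BrC/C=C(\C)[C@@H]1C=C2C(C)(C)C[C@H](O[Si](C)(C)C(C)(C)C)C[C@@]2(C)O1 | intermediate (not isolated)
19 | {(2E)-3-[(2S,6S,7aR)-6-(TBSO)-4,4,7a-trimethyl-2,4,5,6,7,7a-hexahydro-1-benzofuran-2-yl]but-2-en-1-yl}triphenylphosphonium bromide | [Br-].C(/C=C(\C)[C@@H]1C=C2C(C)(C)C[C@H](O[Si](C)(C)C(C)(C)C)C[C@@]2(C)O1)[P+](c1ccccc1)(c1ccccc1)c1ccccc1 | intermediate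
20 | (R)-α-ionone | CC1=CCCC(C)(C)[C@H]1/C=C/C(C)=O | starting material
21 | triethyl phosphonoacetate | CCOC(=O)CP(=O)(OCC)OCC | starting material
22 | ethyl (2E,4E)-3-methyl-5-[(1R)-2,6,6-trimethylcyclohex-2-en-1-yl]penta-2,4-dienoate | CC1=CCCC(C)(C)[C@H]1/C=C/C(C)=C/C(=O)OCC | intermediate
23 | ethyl (2E,4E)-3-methyl-5-[(1R)-2,6,6-trimethyl-4-oxocyclohex-2-en-1-yl]penta-2,4-dienoate | CC1=CC(=O)CC(C)(C)[C@H]1/C=C/C(C)=C/C(=O)OCC | intermediate
24 | ethyl (2E,4E)-5-[(1R,4R)-4-hydroxy-2,6,6-trimethylcyclohex-2-en-1-yl]-3-methylpenta-2,4-dienoate | CC1=C[C@H](O)CC(C)(C)[C@H]1/C=C/C(C)=C/C(=O)OCC | intermediate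
25 | ethyl (2E,4E)-5-[(1R,4R)-4-(TBSO)-2,6,6-trimethylcyclohex-2-en-1-yl]-3-methylpenta-2,4-dienoate | CC1=C[C@H](O[Si](C)(C)C(C)(C)C)CC(C)(C)[C@H]1/C=C/C(C)=C/C(=O)OCC | intermediate
26 | (2E,4E)-5-[(1R,4R)-4-(TBSO)-2,6,6-trimethylcyclohex-2-en-1-yl]-3-methylpenta-2,4-dien-1-ol | CC1=C[C@H](O[Si](C)(C)C(C)(C)C)CC(C)(C)[C@H]1/C=C/C(C)=C/CO | intermediate
27 | {[(1R,4R)-4-[(1E,3E)-5-bromo-3-methylpenta-1,3-dien-1-yl]-3,5,5-trimethylcyclohex-2-en-1-yl]oxy}(tert-butyl)dimethylsilane | CC1=C[C@H](O[Si](C)(C)C(C)(C)C)CC(C)(C)[C@H]1/C=C/C(C)=C/CBr | intermediate (not isolated)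
28 | {(2E,4E)-5-[(1R,4R)-4-(TBSO)-2,6,6-trimethylcyclohex-2-en-1-yl]-3-methylpenta-2,4-dien-1-yl}triphenylphosphonium bromide | CC1=C[C@H](O[Si](C)(C)C(C)(C)C)CC(C)(C)[C@H]1/C=C/C(C)=C/C[P+](c1ccccc1)(c1ccccc1)c1ccccc1.[Br-] | intermediate
29 | (2E,4E,6E)-2,7-dimethylocta-2,4,6-trienedial | O=C/C(C)=C/C=C/C=C(C)/C=O | starting material
30 | (2E,4E,6E,8E,10E,12E)-13-[(1R,4R)-4-(TBSO)-2,6,6-trimethylcyclohex-2-en-1-yl]-2,7,11-trimethyltrideca-2,4,6,8,10,12-hexaenal | CC1=C[C@H](O[Si](C)(C)C(C)(C)C)CC(C)(C)[C@H]1/C=C/C(C)=C/C=C/C(C)=C/C=C/C=C(C)/C=O | intermediate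
31 | all-E (3S,5R,8S,3'R,6'R)-3,3'-bis(TBSO)-5,8-epoxy-5,8-dihydro-β,ε-carotene | CC1=C[C@H](O[Si](C)(C)C(C)(C)C)CC(C)(C)[C@H]1/C=C/C(C)=C/C=C/C(C)=C/C=C/C=C(C)/C=C/C=C(\C)[C@@H]1C=C2C(C)(C)C[C@H](O[Si](C)(C)C(C)(C)C)C[C@@]2(C)O1 | intermediate
32 | all-E (3S,5R,8S,3'R,6'R)-5,8-epoxy-5,8-dihydro-β,ε-carotene-3,3'-diol | CC1=C[C@H](O)CC(C)(C)[C@H]1/C=C/C(C)=C/C=C/C(C)=C/C=C/C=C(C)/C=C/C=C(\C)[C@@H]1C=C2C(C)(C)C[C@H](O)C[C@@]2(C)O1 | target

**Count**
Total: 22 steps. Longest linear sequence: 13 steps (1–4, 7–13, 21, 22, from actinol).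

**Steps most likely to fail**

Step 10. The selenium electrophile may engage the shielded tetrasubstituted alkene too slowly, or oxygen may be delivered to the face syn to the silyloxy group.

Step 21. The ylide from 19 may lose its allylic ring oxygen by vinylogous elimination, or C8 may epimerise under base. The fallback reverses the polarity; it sets out from 17 and 30 and returns at 31. Alcohol 17 is oxidised with MnO2 to the furanoid enal F1. Aldehyde 30 is reduced with NaBH4 to the C25 alcohol F2, brominated (CBr4, PPh3, 2,6-lutidine) to the C25 bromide F3 and quaternised with PPh3 to the C25 phosphonium bromide F4. The ylide of F4 (NaOMe) is condensed with F1, followed by the same thermal equilibration, to give 31.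

Step 16. The hydride may be delivered to the wrong ring face (cis alcohol), or conjugate reduction may compete. The fallback sets out from 23 and returns at 24. Luche reduction (NaBH4, CeCl3, MeOH) is expected to favour axial attack and give the cis alcohol F5. Mitsunobu inversion (4-nitrobenzoic acid, PPh3, diisopropyl azodicarboxylate) gives the trans 4-nitrobenzoate F6, and ethanolysis (K2CO3, EtOH) gives 24.

**Further compounds**
F1 | step 21 | (2E)-3-[(2S,6S,7aR)-6-(TBSO)-4,4,7a-trimethyl-2,4,5,6,7,7a-hexahydro-1-benzofuran-2-yl]but-2-enal | O=C/C=C(\C)[C@@H]1C=C2C(C)(C)C[C@H](O[Si](C)(C)C(C)(C)C)C[C@@]2(C)O1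
F2 | step 21 | (2E,4E,6E,8E,10E,12E)-13-[(1R,4R)-4-(TBSO)-2,6,6-trimethylcyclohex-2-en-1-yl]-2,7,11-trimethyltrideca-2,4,6,8,10,12-hexaen-1-ol | CC1=C[C@H](O[Si](C)(C)C(C)(C)C)CC(C)(C)[C@H]1/C=C/C(C)=C/C=C/C(C)=C/C=C/C=C(C)/CO
F3 | step 21 | the corresponding C25 allylic bromide (1-bromo analogue of F2) | CC1=C[C@H](O[Si](C)(C)C(C)(C)C)CC(C)(C)[C@H]1/C=C/C(C)=C/C=C/C(C)=C/C=C/C=C(C)/CBr
F4 | step 21 | {(2E,4E,6E,8E,10E,12E)-13-[(1R,4R)-4-(TBSO)-2,6,6-trimethylcyclohex-2-en-1-yl]-2,7,11-trimethyltrideca-2,4,6,8,10,12-hexaen-1-yl}triphenylphosphonium bromide | CC1=C[C@H](O[Si](C)(C)C(C)(C)C)CC(C)(C)[C@H]1/C=C/C(C)=C/C=C/C(C)=C/C=C/C=C(C)/C[P+](c1ccccc1)(c1ccccc1)c1ccccc1.[Br-]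
F5 | step 16 | ethyl (2E,4E)-5-[(1R,4S)-4-hydroxy-2,6,6-trimethylcyclohex-2-en-1-yl]-3-methylpenta-2,4-dienoate | CC1=C[C@@H](O)CC(C)(C)[C@H]1/C=C/C(C)=C/C(=O)OCC
F6 | step 16 | (1R,4R)-4-[(1E,3E)-5-ethoxy-3-methyl-5-oxopenta-1,3-dien-1-yl]-3,5,5-trimethylcyclohex-2-en-1-yl 4-nitrobenzoate | CC1=C[C@H](OC(=O)c2ccc(cc2)[N+](=O)[O-])CC(C)(C)[C@H]1/C=C/C(C)=C/C(=O)OCC
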